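The one difficult bond is the tetra-ortho-substituted biaryl axis between coumarin C8 and C6 of flavone ring A. Both carbons sit next to phenolic oxygens (coumarin O7; flavone O5 and O7). Coumarin O7 and flavone O5 are therefore tied together through one CH2 unit, and the coupling is run intramolecularly. In a single operation palladium replaces the C8–I bond and the C6–H bond by the C8–C6 bond and closes a sacrificial dibenzo-1,3-dioxepine. The precursor is 7,4'-di-O-benzylapigenin carrying an (8-iodocoumarin-7-yl)oxymethyl group on O5. One later BCl3 treatment removes the bridge and the benzyl groups together.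

Key step: step 6

Assumption: the target SMILES carries no axial descriptor and has no stereocentre, so the hindered C8–C6 axis is made and delivered as a racemate.

Design remarks:
- **Spectator ethers.** They are benzyl, so the end game needs only cold BCl3. Forcing dealkylation, with its risk of aryl migration from C6 to C8, is avoided.
- **Chloromethyl ether.** It is made through an O,S-acetal, because a dihalomethane tends to link two phenoxides symmetrically.
- **Halide.** Iodide is kept because C8 iodination of umbelliferone is reliable. Ag2CO3 is added in the key step to remove iodide from the catalyst.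

Step 1
Reactants: 1 umbelliferone (7-hydroxycoumarin)
Product: 2 7-hydroxy-8-iodocoumarin
Conditions: I2 (1.0 equiv), KI, 20% aq NH3, 0 °C → rt
Reagents that add atoms: iodine, II
Why: Electrophilic aromatic iodination of the phenoxide, which in 7-hydroxycoumarins goes to C8 (the ortho carbon between O7 and the ring-fusion carbon C8a, the site also chosen by Mannich, Duff and Claisen reactions of umbelliferone), while one equivalent of iodine holds back a second iodination at C6.

Step 2
Reactants: 2 7-hydroxy-8-iodocoumarin; 3 chloromethyl methyl sulfide
Product: 4 8-iodo-7-[(methylsulfanyl)methoxy]coumarin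
Conditions: NaH, DMF, 0 °C → rt
Reagents that add atoms: none
Why: Williamson ether synthesis that turns the acidic phenol into a stable, chromatographable O,S-acetal (methylthiomethyl ether), chosen because a dihalomethane would mainly give the symmetrical bis(aryloxy)methane.

Step 3
Reactants: 4 8-iodo-7-[(methylsulfanyl)methoxy]coumarin
Product: 5 7-(chloromethoxy)-8-iodocoumarin (used crude)
Conditions: SO2Cl2 (1.0 equiv), CH2Cl2, 0 °C; volatiles removed in vacuo
Reagents that add atoms: sulfuryl chloride, O=S(=O)(Cl)Cl
Why: Chlorinolysis of an O,S-acetal, in which sulfur (by far the most nucleophilic site) is chlorinated to a chlorosulfonium ion that expels MeSCl and chloride captures the aryloxymethyl cation, a standard entry to aryl chloromethyl ethers that leaves the electron-poor iodocoumarin ring untouched.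

Step 4
Reactants: 6 apigenin
Product: 7 7,4'-di-O-benzylapigenin (5-OH free)
Conditions: BnBr (2.1 equiv), K2CO3 (2.2 equiv), DMF, rt
Reagents that add atoms: benzyl bromide, BrCc1ccccc1
Why: Chemoselective Williamson benzylation, since the 7- and 4'-hydroxyls are the acidic ones whereas the 5-hydroxyl is locked in a hydrogen bond to the C4 carbonyl and stays free with a weak base at room temperature.

Step 5
Reactants: 5 7-(chloromethoxy)-8-iodocoumarin; 7 7,4'-di-O-benzylapigenin
Product: 8 7,4'-di-O-benzyl-5-O-{[(8-iodo-2-oxo-2H-chromen-7-yl)oxy]methyl}apigenin
Conditions: 7, NaH (1.1 equiv), DMF, 0 °C; then 5 (1.3 equiv), 0 °C → rt; chromatography on Et3N-washed silica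
Reagents that add atoms: none
Why: Williamson-type SN2 alkylation, in which NaH fully deprotonates the chelated 5-hydroxyl (the only nucleophilic site left in 7) and the alpha-chloro ether is as reactive as the chloromethyl methyl ether routinely used to protect this position in flavones.

Step 6
Reactants: 8 7,4'-di-O-benzyl-5-O-{[(8-iodo-2-oxo-2H-chromen-7-yl)oxy]methyl}apigenin
Product: 9 methylene-bridged biaryl, i.e. 7,4'-di-O-benzyl-6-(7-hydroxy-2-oxo-2H-chromen-8-yl)apigenin with coumarin O7 and flavone O5 joined by one CH2 (dibenzo[d,f][1,3]dioxepine core, racemic axis)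
Conditions: Pd(OAc)2 (10 mol%), PCy3·HBF4 (20 mol%), PivOH (30 mol%), K2CO3 (2 equiv), Ag2CO3 (0.5 equiv), DMA (0.02 M), 110 °C
Reagents that add atoms: none
Why: The cycle opens with oxidative addition of the coumarin C8–I bond to zerovalent palladium (formed in situ from Pd(OAc)2 and PCy3), Ag2CO3 takes away the iodide that otherwise slows catalysis with aryl iodides, and the pivalate that binds in its place removes the C6 proton of flavone ring A while the metal takes the carbon (concerted metalation–deprotonation). The eight-membered diarylpalladium ring that results collapses by reductive elimination, so the seven-membered 1,3-dioxepine (flavone C5, O5, CH2, coumarin O7, C7, C8, flavone C6) is closed at its aryl–aryl edge by C–C bond formation. The closest known reaction type is the intramolecular direct arylation of tethered aryl halides, established for six- and seven-membered rings and for removable links between two phenols. No stereocentre is formed and the new axis arises as a racemate. Site selectivity is needed on both rings: on the coumarin the halogen marks C8, and on the flavone the short O–CH2–O link anchored at O5 can deliver palladium only to C6, because the second ortho carbon is the ring-fusion atom C4a and C8–H, C3–H, ring B and the benzyl groups are too remote. Because both partners sit in one molecule the crowding by four ortho substituents is affordable, the two flanking oxygens acidify C6–H, and high dilution holds back intermolecular Heck-type attack on the two enone C=C bonds.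

Step 7
Reactants: 9 methylene-bridged biaryl
Product: 11 6-(7-hydroxy-2-oxo-2H-chromen-8-yl)apigenin (target), via chloromethyl ether 10 (not isolated)
Conditions: BCl3 (8 equiv), C6HMe5 (8 equiv), CH2Cl2, −78 → 0 °C; then THF–H2O, rt
Reagents that add atoms: boron trichloride, ClB(Cl)Cl (its chlorine appears only in 10; no reagent atom remains in 11)
Why: Lewis-acid ether cleavage, in which BCl3 held between the C4 carbonyl and O5 breaks the O5–CH2 bond as in the familiar selective 5-O-dealkylation of flavones, the two aryl benzyl ethers fall at low temperature with pentamethylbenzene as a non-basic trap for benzyl cations, the chloromethyl ether left on coumarin O7 loses formaldehyde on aqueous quench, and the cold conditions avoid the Wessely–Moser shift of the aryl group from C6 to C8 that hot protic acid can cause.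

Compound list
1 | umbelliferone | O=c1ccc2ccc(O)cc2o1 | starting material
2 | 7-hydroxy-8-iodocoumarin | O=c1ccc2ccc(O)c(I)c2o1 | intermediate
3 | chloromethyl methyl sulfide | ClCSC | starting material
4 | 8-iodo-7-[(methylsulfanyl)methoxy]coumarin | CSCOc1ccc2ccc(=O)oc2c1I | intermediate
5 | 7-(chloromethoxy)-8-iodocoumarin | ClCOc1ccc2ccc(=O)oc2c1I | intermediate
6 | apigenin | O=c1cc(-c2ccc(O)cc2)oc2cc(O)cc(O)c12 | starting material
7 | 7,4'-di-O-benzylapigenin | O=c1cc(-c2ccc(OCc3ccccc3)cc2)oc2cc(OCc3ccccc3)cc(O)c12 | intermediate
8 | 7,4'-di-O-benzyl-5-O-{[(8-iodo-2-oxo-2H-chromen-7-yl)oxy]methyl}apigenin | c1ccccc1COc1ccc(cc1)-c1cc(=O)c2c(OCOc3ccc4ccc(=O)oc4c3I)cc(OCc3ccccc3)cc2o1 | intermediate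
9 | methylene-bridged biaryl (7,4'-di-O-benzyl target with coumarin O7 and flavone O5 tied as a formaldehyde acetal) | c1ccccc1COc1ccc(cc1)-c1cc(=O)c2c3OCOc4ccc5ccc(=O)oc5c4-c3c(OCc3ccccc3)cc2o1 | intermediate
10 | 6-[7-(chloromethoxy)-2-oxo-2H-chromen-8-yl]apigenin (present in the flask as its boron phenoxides) | O=c1ccc2ccc(OCCl)c(-c3c(O)cc4oc(-c5ccc(O)cc5)cc(=O)c4c3O)c2o1 | intermediate
11 | 6-(7-hydroxy-2-oxo-2H-chromen-8-yl)apigenin, CNP0223343.0 | O=c1ccc2ccc(O)c(-c3c(O)cc4oc(-c5ccc(O)cc5)cc(=O)c4c3O)c2o1 | target

Total step count: 7. Longest linear sequence: 6 (steps 1, 2, 3, 5, 6, 7, from umbelliferone).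

Steps most likely to fail

**Step 6.**
- *Risk.* Reduction of the C–I bond, or migration of palladium onto the acetal CH2, may outrun the slow C–H cleavage at the crowded C6. Carboxylate attack on the acetal carbon may also strip the tether.
- *Fallback.* Both carbons are pre-activated and joined by reductive coupling instead of C–H activation. It sets out from 7 (with 5) and returns at 9. Iodination of 7 with benzyltrimethylammonium dichloroiodate and CaCO3 in CH2Cl2–MeOH is steered to C6 by the free chelated 5-hydroxyl and should give 7,4'-di-O-benzyl-6-iodoapigenin F1. Alkylation of its sodium salt with 5 under the conditions of step 5 gives 7,4'-di-O-benzyl-6-iodo-5-O-{[(8-iodo-2-oxo-2H-chromen-7-yl)oxy]methyl}apigenin F2. An intramolecular Ullmann coupling (activated copper powder, DMF, 130 °C) then joins the two iodinated carbons and rejoins the route at 9.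

**Step 5.**
- *Risk.* O-alkylation of the chelated, flanked phenoxide may be slow and lose out to hydrolysis or self-condensation of the moisture-sensitive alpha-chloro ether.
- *Fallback.* The roles of the two halves are exchanged. It sets out from 7 (with 3 and 2) and returns at 8. The difficult alkylation of O5 is done with the bench-stable 3, which tolerates excess and heating (NaH, DMF, 60 °C), to give 7,4'-di-O-benzyl-5-O-(methylsulfanylmethyl)apigenin F3. SO2Cl2 (1.0 equiv, CH2Cl2, −78 °C) converts it into 7,4'-di-O-benzyl-5-O-(chloromethyl)apigenin F4. This is added crude to the caesium salt of 2 (Cs2CO3, DMF, 0 °C → rt), an unchelated and much better nucleophile, to give 8.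

**Step 7.**
- *Risk.* The bridge may open incompletely, or the liberated benzyl and oxymethyl cations may re-attack the electron-rich C8 of ring A.
- *Fallback.* The two kinds of protecting group are removed separately, with no free carbon electrophile at either stage. It sets out from 9 and returns at 11. Neutral transfer hydrogenolysis (Pd/C, 1,4-cyclohexadiene, THF–EtOH, rt, stopped once both benzyl groups are gone so that the coumarin C3=C4 bond is spared) gives the methylene-bridged 7,4'-diol F5. Transthioacetalisation (ethane-1,2-dithiol, BF3·OEt2, CH2Cl2–MeCN, 0 °C → rt) then hands the acetal carbon directly to sulfur and releases 11.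

Further compounds
F1 | step 6 | 7,4'-di-O-benzyl-6-iodoapigenin | O=c1cc(-c2ccc(OCc3ccccc3)cc2)oc2cc(OCc3ccccc3)c(I)c(O)c12
F2 | step 6 | 7,4'-di-O-benzyl-6-iodo-5-O-{[(8-iodo-2-oxo-2H-chromen-7-yl)oxy]methyl}apigenin | c1ccccc1COc1ccc(cc1)-c1cc(=O)c2c(OCOc3ccc4ccc(=O)oc4c3I)c(I)c(OCc3ccccc3)cc2o1
F3 | step 5 | 7,4'-di-O-benzyl-5-O-(methylsulfanylmethyl)apigenin | CSCOc1cc(OCc2ccccc2)cc2oc(-c3ccc(OCc4ccccc4)cc3)cc(=O)c12
F4 | step 5 | 7,4'-di-O-benzyl-5-O-(chloromethyl)apigenin | ClCOc1cc(OCc2ccccc2)cc2oc(-c3ccc(OCc4ccccc4)cc3)cc(=O)c12
F5 | step 7 | methylene-bridged 7,4'-diol (target with coumarin O7 and flavone O5 tied as a formaldehyde acetal) | Oc1ccc(cc1)-c1cc(=O)c2c3OCOc4ccc5ccc(=O)oc5c4-c3c(O)cc2o1
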